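**Plan**

1. Numbering used below (own): C1 = ring carbon bearing =CH2; C2, C6 = ring-fusion CH; C3, C4, C5 = rest of the cyclopentene (C5 bears CH3); C7 = CHOH; C8 = CH bearing the side chain; C9 = CH2; C10 = CHOAc; C11–C15 = side chain outward; β = face of the C7 hydroxyl.
2. Retrosynthetic cuts, in order: C13=C14 (cross-metathesis); C1=CH2 and C10–O (back to a C1 ketone); C2–C3 plus C5–C6 of the cyclopentene (formal [3+2] of a cyclohept-2-enone with a but-2-ynylsilane); C2=C6 of the seven-membered ring (RCM); C6–C7 and C1–C2 (vinyl additions); C8–C9 (lactone alkylation).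
3. Enabling feature: in ring C2–C3–C4=C5–C6 the methyl-bearing sp2 carbon C5 sits on C6 (β to C1, the masked ketone under the exocyclic methylene) and the CH2 C3 sits on C2 (α to C1). The ring is therefore a nucleophile-at-β/electrophile-at-α three-carbon unit on the C1 enone, and the C7 oxygen next to C6 steers the face.
4. Forward order of rings: temporary δ-lactone (steps 1–2) → seven-membered ring by RCM (step 7) → cyclopentene by [3+2] annulation (step 11, last ring) → C10/C1 and side-chain finish.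
5. Stereochemistry: C11 from the commercial half-ester; C8 by trans-alkylation of the lactone; C7 by Felkin–Anh vinyl addition; C6 by annulation anti to the C7 silyl ether; C2 by equilibration to the trans-fused ketone; C10 by axial bromination then SN2 inversion; C13=C14 (E) by cross-metathesis.

Key step: step 11

Assumption: the configurations in the target SMILES are taken as absolute, and 1, 3, 14 and 22 are bought as such.

**Route**

Step 1
Reactants: 1 methyl hydrogen (R)-3-methylglutarate [(3R)-5-methoxy-3-methyl-5-oxopentanoic acid]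
Product: 2 (4S)-4-methyloxan-2-one
Conditions: LiBH4, THF, 0 °C to rt; then 2 M HCl, rt
Reagents that add atoms: none
Why: Chemoselective borohydride reduction of the ester beside the lithium carboxylate, then acid lactonisation, should give the δ-lactone with C11 taken unchanged from the half-ester.

Step 2
Reactants: 2 (4S)-4-methyloxan-2-one; 3 3-bromo-1,1-dimethoxypropane
Product: 4 (3R,4S)-3-(3,3-dimethoxypropyl)-4-methyloxan-2-one
Conditions: LDA, THF, −78 °C; then 3, HMPA, −78 to −30 °C
Reagents that add atoms: none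
Why: Enolate alkylation of a 4-substituted δ-lactone occurs anti to the C4 methyl group (1,2-induction), which should set C8 trans to the C11 methyl as the target requires.

Step 3
Reactants: 4 (3R,4S)-3-(3,3-dimethoxypropyl)-4-methyloxan-2-one
Product: 6 (3R,4R,5S)-4-(3,3-dimethoxypropyl)-5-methylhept-1-ene-3,7-diol, via lactol 5 (not isolated)
Conditions: DIBAL-H, CH2Cl2, −78 °C; then CH2=CHMgBr (4 equiv), THF, −78 to 0 °C
Reagents that add atoms: vinylmagnesium bromide C=C[Mg]Br
Why: Partial lactone reduction and Grignard addition to the open hydroxy-aldehyde should follow the Felkin–Anh model (branched C11 arm as the large group) to give the C7 carbinol with oxygen cis to the C11 arm in the later ring, the minor epimer being removed by chromatography.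

Step 4
Reactants: 6 (3R,4R,5S)-4-(3,3-dimethoxypropyl)-5-methylhept-1-ene-3,7-diol
Product: 8 (3R,4R,5S)-4-(3,3-dimethoxypropyl)-5-methyl-7-[(triethylsilyl)oxy]-3-[(triisopropylsilyl)oxy]hept-1-ene, via mono-triethylsilyl ether 7 (not isolated)
Conditions: TESCl (1.05 equiv), imidazole, CH2Cl2, −40 °C; then TIPSOTf, 2,6-lutidine, 0 °C
Reagents that add atoms: chlorotriethylsilane CC[Si](Cl)(CC)CC; triisopropylsilyl trifluoromethanesulfonate CC(C)[Si](OS(=O)(=O)C(F)(F)F)(C(C)C)C(C)C
Why: Kinetic silylation caps the primary alcohol as an acid-labile TES ether, and the hindered allylic C7 alcohol is then protected as the acid-stable TIPS ether that later directs the annulation.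

Step 5
Reactants: 8 (3R,4R,5S)-4-(3,3-dimethoxypropyl)-5-methyl-7-[(triethylsilyl)oxy]-3-[(triisopropylsilyl)oxy]hept-1-ene
Product: 9 (4R,5R)-4-[(2S)-4-hydroxybutan-2-yl]-5-[(triisopropylsilyl)oxy]hept-6-enal
Conditions: AcOH/THF/H2O 3:1:1, 40 °C
Reagents that add atoms: water O
Why: Mild aqueous acid should hydrolyse the dimethyl acetal and the primary TES ether together while the secondary TIPS ether survives (acetal hydrolysis with selective desilylation).

Step 6
Reactants: 9 (4R,5R)-4-[(2S)-4-hydroxybutan-2-yl]-5-[(triisopropylsilyl)oxy]hept-6-enal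
Product: 10 (3R,4R)-4-[(2S)-4-hydroxybutan-2-yl]-3-[(triisopropylsilyl)oxy]nona-1,8-dien-7-ol (both epimers at the new carbinol, C1 in the numbering used here)
Conditions: CH2=CHMgBr (3 equiv), THF, −78 to 0 °C
Reagents that add atoms: vinylmagnesium bromide C=C[Mg]Br
Why: Grignard 1,2-addition gives the second allylic alcohol, whose configuration is irrelevant because C1 is oxidised in step 8.

Step 7
Reactants: 10 (3R,4R)-4-[(2S)-4-hydroxybutan-2-yl]-3-[(triisopropylsilyl)oxy]nona-1,8-dien-7-ol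
Product: 11 (4R,5R)-5-[(2S)-4-hydroxybutan-2-yl]-4-[(triisopropylsilyl)oxy]cyclohept-2-en-1-ol (both epimers at C1)
Conditions: Grubbs II (3 mol%), CH2Cl2 (5 mM), 40 °C
Reagents that add atoms: none
Why: Ring-closing metathesis of the 1,8-diene should form the seven-membered ring with a cis C2=C6 alkene, no other alkene being present at this stage.

Step 8
Reactants: 11 (4R,5R)-5-[(2S)-4-hydroxybutan-2-yl]-4-[(triisopropylsilyl)oxy]cyclohept-2-en-1-ol
Product: 12 (3S)-3-[(1R,2R)-5-oxo-2-[(triisopropylsilyl)oxy]cyclohept-3-en-1-yl]butanal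
Conditions: Dess–Martin periodinane (2.5 equiv), NaHCO3, CH2Cl2, 0 °C to rt
Reagents that add atoms: none
Why: Dess–Martin oxidation converts the allylic alcohol into the enone and the primary alcohol into the aldehyde in one operation without epimerising C8 or C11.

Step 9
Reactants: 12 (3S)-3-[(1R,2R)-5-oxo-2-[(triisopropylsilyl)oxy]cyclohept-3-en-1-yl]butanal
Product: 13 (4R,5R)-5-[(2S)-pent-4-en-2-yl]-4-[(triisopropylsilyl)oxy]cyclohept-2-en-1-one
Conditions: Ph3PCH3Br, KHMDS, THF, 0 °C; then 12 (1.0 equiv of ylide), −78 °C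
Reagents that add atoms: methyltriphenylphosphonium bromide C[P+](c1ccccc1)(c1ccccc1)c1ccccc1.[Br-]
Why: Wittig methylenation with the non-stabilised ylide is much faster at the aldehyde than at the hindered conjugated ring ketone, so the side-chain allyl terminus is unveiled only after the metathesis step.

Step 10
Reactants: 14 but-2-yne
Product: 15 (but-2-yn-1-yl)triisopropylsilane
Conditions: n-BuLi, TMEDA, Et2O, 0 °C; then TIPSOTf, −78 °C to rt
Reagents that add atoms: triisopropylsilyl trifluoromethanesulfonate CC(C)[Si](OS(=O)(=O)C(F)(F)F)(C(C)C)C(C)C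
Why: Propargylic lithiation of but-2-yne and silylation at the CH2 terminus with the bulky silyl triflate should give the propargylsilane, any allenyl isomer being removed by distillation.

Step 11
Reactants: 13 (4R,5R)-5-[(2S)-pent-4-en-2-yl]-4-[(triisopropylsilyl)oxy]cyclohept-2-en-1-one; 15 (but-2-yn-1-yl)triisopropylsilane
Product: 16 (3aR,7R,8S,8aR)-1-methyl-7-[(2S)-pent-4-en-2-yl]-2-(triisopropylsilyl)-8-[(triisopropylsilyl)oxy]-3a,5,6,7,8,8a-hexahydroazulen-4(3H)-one (cis-fused)
Conditions: TiCl4 (1.2 equiv), 15 (2 equiv), CH2Cl2, −78 °C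
Reagents that add atoms: none
Why: TiCl4 activates enone 13 and the methyl-bearing alkyne carbon of 15 adds to C6 (Hosomi–Sakurai-type conjugate addition) to give a β-silyl vinyl cation; a 1,2-shift of the bulky silyl group turns this into a 2-silylallyl cation, which the titanium enolate captures through C2 at the cationic CH2 terminus. The closest known reaction type is the Danheiser [3+2] annulation of allenyl- and propargylsilanes with enones, in which a triisopropylsilyl group suppresses the competing desilylation to an allene. The cyclopentene is closed in a 5-(enolexo)-endo mode at the terminus of the allyl cation, the whole being a formal [3+2] cycloaddition across C2=C6. C6 is set by attack anti to the adjacent C7 silyloxy group (the C8 side chain lies on the same blocked face), and C2 follows from the geometric need for a cis-fused closure, so 16 has the C6 configuration of the target and a C2 configuration that step 12 corrects. Regiochemistry is fixed by polarity (nucleophilic carbon to the β-carbon C6, cationic CH2 to the α-carbon C2), which puts CH3 on C5 and leaves C4 as a vinylsilane. The selectivity needed is annulation over simple conjugate transfer of the butynyl unit, which the TIPS group and the low temperature should secure.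

Step 12
Reactants: 16 (3aR,7R,8S,8aR)-1-methyl-7-[(2S)-pent-4-en-2-yl]-2-(triisopropylsilyl)-8-[(triisopropylsilyl)oxy]-3a,5,6,7,8,8a-hexahydroazulen-4(3H)-one
Product: 18 (3aS,7R,8S,8aR)-1-methyl-7-[(2S)-pent-4-en-2-yl]-8-[(triisopropylsilyl)oxy]-3a,5,6,7,8,8a-hexahydroazulen-4(3H)-one (trans-fused), via cis-fused ketone 17 (not isolated)
Conditions: TFA, CH2Cl2, 0 °C to rt; concentrate; then K2CO3, MeOH, rt
Reagents that add atoms: none
Why: ipso-Protodesilylation of the vinylsilane (protonation at C4 gives the tertiary β-silyl cation at C5, so the alkene stays at C4=C5) is followed by base equilibration of C2 through the C1 enolate to the trans-fused hydroazulenone, which should be favoured because its twist-chair carries the C3, C5 and C8 substituents equatorially.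

Step 13
Reactants: 18 (3aS,7R,8S,8aR)-1-methyl-7-[(2S)-pent-4-en-2-yl]-8-[(triisopropylsilyl)oxy]-3a,5,6,7,8,8a-hexahydroazulen-4(3H)-one
Product: 19 (3aS,5S,7R,8S,8aR)-5-bromo-1-methyl-7-[(2S)-pent-4-en-2-yl]-8-[(triisopropylsilyl)oxy]-3a,5,6,7,8,8a-hexahydroazulen-4(3H)-one
Conditions: LDA, THF, −78 °C; then NBS, −78 °C
Reagents that add atoms: N-bromosuccinimide O=C1CCC(=O)N1Br
Why: LDA deprotonates the C10 methylene (kinetic enolate, away from the ring-fusion methine) and α-bromination should occur on the open α-face anti to the pseudo-axial C8 side chain to give the axial 10α-bromo ketone, the epimer also preferred at equilibrium.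

Step 14
Reactants: 19 (3aS,5S,7R,8S,8aR)-5-bromo-1-methyl-7-[(2S)-pent-4-en-2-yl]-8-[(triisopropylsilyl)oxy]-3a,5,6,7,8,8a-hexahydroazulen-4(3H)-one
Product: 20 (3aS,5R,7R,8S,8aR)-1-methyl-4-oxo-7-[(2S)-pent-4-en-2-yl]-8-[(triisopropylsilyl)oxy]-3,3a,4,5,6,7,8,8a-octahydroazulen-5-yl acetate
Conditions: CsOAc, DMF, rt
Reagents that add atoms: caesium acetate [Cs+].CC([O-])=O
Why: SN2 displacement of the activated α-keto bromide by acetate proceeds with inversion and should install the equatorial 10β-acetate.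

Step 15
Reactants: 20 (3aS,5R,7R,8S,8aR)-1-methyl-4-oxo-7-[(2S)-pent-4-en-2-yl]-8-[(triisopropylsilyl)oxy]-3,3a,4,5,6,7,8,8a-octahydroazulen-5-yl acetate
Product: 21 (3aR,4S,5R,7R,8aS)-3-methyl-8-methylidene-5-[(2S)-pent-4-en-2-yl]-4-[(triisopropylsilyl)oxy]-1,3a,4,5,6,7,8,8a-octahydroazulen-7-yl acetate
Conditions: Zn, CH2Br2, TiCl4, THF/CH2Cl2, 0 °C to rt
Reagents that add atoms: dibromomethane BrCBr
Why: The non-basic Takai–Lombardo methylenation converts the hindered, enolisable α-acetoxy ketone into the exocyclic alkene without touching the acetate or epimerising C2 and C10.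

Step 16
Reactants: 21 (3aR,4S,5R,7R,8aS)-3-methyl-8-methylidene-5-[(2S)-pent-4-en-2-yl]-4-[(triisopropylsilyl)oxy]-1,3a,4,5,6,7,8,8a-octahydroazulen-7-yl acetate; 22 2-methylbut-3-en-2-ol
Product: 23 (3aR,4S,5R,7R,8aS)-5-[(2S,4E)-6-hydroxy-6-methylhept-4-en-2-yl]-3-methyl-8-methylidene-4-[(triisopropylsilyl)oxy]-1,3a,4,5,6,7,8,8a-octahydroazulen-7-yl acetate
Conditions: Hoveyda–Grubbs II (5 mol%), 22 (10 equiv), CH2Cl2, 40 °C
Reagents that add atoms: none
Why: Cross-metathesis of the only monosubstituted alkene with the tertiary allylic alcohol should give the E-alkene for steric reasons, the 1,1-disubstituted and trisubstituted ring alkenes being unreactive.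

Step 17
Reactants: 23 (3aR,4S,5R,7R,8aS)-5-[(2S,4E)-6-hydroxy-6-methylhept-4-en-2-yl]-3-methyl-8-methylidene-4-[(triisopropylsilyl)oxy]-1,3a,4,5,6,7,8,8a-octahydroazulen-7-yl acetate
Product: 24 (3aR,4S,5R,7R,8aS)-4-hydroxy-5-[(2S,4E)-6-hydroxy-6-methylhept-4-en-2-yl]-3-methyl-8-methylidene-1,3a,4,5,6,7,8,8a-octahydroazulen-7-yl acetate
Conditions: TBAF, AcOH, THF, rt to 40 °C
Reagents that add atoms: none
Why: Buffered fluoride desilylation should free the C7 hydroxyl without acetate migration or ionisation of the tertiary allylic alcohol.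

**Compound list**

1 | methyl hydrogen (R)-3-methylglutarate | COC(=O)C[C@H](C)CC(=O)O | starting material
2 | (4S)-4-methyloxan-2-one | O=C1C[C@@H](C)CCO1 | intermediate
3 | 3-bromo-1,1-dimethoxypropane | COC(CCBr)OC | starting material
4 | (3R,4S)-3-(3,3-dimethoxypropyl)-4-methyloxan-2-one | O=C1[C@H](CCC(OC)OC)[C@@H](C)CCO1 | intermediate
5 | (3R,4S)-3-(3,3-dimethoxypropyl)-4-methyloxan-2-ol (lactol, both anomers; not isolated) | OC1[C@H](CCC(OC)OC)[C@@H](C)CCO1 | intermediate
6 | (3R,4R,5S)-4-(3,3-dimethoxypropyl)-5-methylhept-1-ene-3,7-diol | C=C[C@@H](O)[C@@H]([C@@H](C)CCO)CCC(OC)OC | intermediate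
7 | (3R,4R,5S)-4-(3,3-dimethoxypropyl)-5-methyl-7-[(triethylsilyl)oxy]hept-1-en-3-ol (not isolated) | C=C[C@@H](O)[C@@H]([C@@H](C)CCO[Si](CC)(CC)CC)CCC(OC)OC | intermediate
8 | (3R,4R,5S)-4-(3,3-dimethoxypropyl)-5-methyl-7-[(triethylsilyl)oxy]-3-[(triisopropylsilyl)oxy]hept-1-ene | C=C[C@@H](O[Si](C(C)C)(C(C)C)C(C)C)[C@@H]([C@@H](C)CCO[Si](CC)(CC)CC)CCC(OC)OC | intermediate
9 | (4R,5R)-4-[(2S)-4-hydroxybutan-2-yl]-5-[(triisopropylsilyl)oxy]hept-6-enal | C=C[C@@H](O[Si](C(C)C)(C(C)C)C(C)C)[C@@H]([C@@H](C)CCO)CCC=O | intermediate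
10 | (3R,4R)-4-[(2S)-4-hydroxybutan-2-yl]-3-[(triisopropylsilyl)oxy]nona-1,8-dien-7-ol (both epimers at the new carbinol) | C=C[C@@H](O[Si](C(C)C)(C(C)C)C(C)C)[C@@H]([C@@H](C)CCO)CCC(O)C=C | intermediate
11 | (4R,5R)-5-[(2S)-4-hydroxybutan-2-yl]-4-[(triisopropylsilyl)oxy]cyclohept-2-en-1-ol (both epimers at C1) | OC1C=C[C@@H](O[Si](C(C)C)(C(C)C)C(C)C)[C@@H]([C@@H](C)CCO)CC1 | intermediate
12 | (3S)-3-[(1R,2R)-5-oxo-2-[(triisopropylsilyl)oxy]cyclohept-3-en-1-yl]butanal | O=C1C=C[C@@H](O[Si](C(C)C)(C(C)C)C(C)C)[C@@H]([C@@H](C)CC=O)CC1 | intermediate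
13 | (4R,5R)-5-[(2S)-pent-4-en-2-yl]-4-[(triisopropylsilyl)oxy]cyclohept-2-en-1-one | O=C1C=C[C@@H](O[Si](C(C)C)(C(C)C)C(C)C)[C@@H]([C@@H](C)CC=C)CC1 | intermediate
14 | but-2-yne | CC#CC | starting material
15 | (but-2-yn-1-yl)triisopropylsilane | CC#CC[Si](C(C)C)(C(C)C)C(C)C | intermediate
16 | (3aR,7R,8S,8aR)-1-methyl-7-[(2S)-pent-4-en-2-yl]-2-(triisopropylsilyl)-8-[(triisopropylsilyl)oxy]-3a,5,6,7,8,8a-hexahydroazulen-4(3H)-one (cis-fused) | O=C1[C@@H]2CC([Si](C(C)C)(C(C)C)C(C)C)=C(C)[C@@H]2[C@@H](O[Si](C(C)C)(C(C)C)C(C)C)[C@@H]([C@@H](C)CC=C)CC1 | intermediate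
17 | (3aR,7R,8S,8aR)-1-methyl-7-[(2S)-pent-4-en-2-yl]-8-[(triisopropylsilyl)oxy]-3a,5,6,7,8,8a-hexahydroazulen-4(3H)-one (cis-fused; not isolated) | O=C1[C@@H]2CC=C(C)[C@@H]2[C@@H](O[Si](C(C)C)(C(C)C)C(C)C)[C@@H]([C@@H](C)CC=C)CC1 | intermediate
18 | (3aS,7R,8S,8aR)-1-methyl-7-[(2S)-pent-4-en-2-yl]-8-[(triisopropylsilyl)oxy]-3a,5,6,7,8,8a-hexahydroazulen-4(3H)-one (trans-fused) | O=C1[C@H]2CC=C(C)[C@@H]2[C@@H](O[Si](C(C)C)(C(C)C)C(C)C)[C@@H]([C@@H](C)CC=C)CC1 | intermediate
19 | (3aS,5S,7R,8S,8aR)-5-bromo-1-methyl-7-[(2S)-pent-4-en-2-yl]-8-[(triisopropylsilyl)oxy]-3a,5,6,7,8,8a-hexahydroazulen-4(3H)-one | O=C1[C@H]2CC=C(C)[C@@H]2[C@@H](O[Si](C(C)C)(C(C)C)C(C)C)[C@@H]([C@@H](C)CC=C)C[C@@H]1Br | intermediate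
20 | (3aS,5R,7R,8S,8aR)-1-methyl-4-oxo-7-[(2S)-pent-4-en-2-yl]-8-[(triisopropylsilyl)oxy]-3,3a,4,5,6,7,8,8a-octahydroazulen-5-yl acetate | O=C1[C@H]2CC=C(C)[C@@H]2[C@@H](O[Si](C(C)C)(C(C)C)C(C)C)[C@@H]([C@@H](C)CC=C)C[C@H]1OC(C)=O | intermediate
21 | (3aR,4S,5R,7R,8aS)-3-methyl-8-methylidene-5-[(2S)-pent-4-en-2-yl]-4-[(triisopropylsilyl)oxy]-1,3a,4,5,6,7,8,8a-octahydroazulen-7-yl acetate | C=C1[C@H]2CC=C(C)[C@@H]2[C@@H](O[Si](C(C)C)(C(C)C)C(C)C)[C@@H]([C@@H](C)CC=C)C[C@H]1OC(C)=O | intermediate
22 | 2-methylbut-3-en-2-ol | C=CC(C)(C)O | starting material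
23 | (3aR,4S,5R,7R,8aS)-5-[(2S,4E)-6-hydroxy-6-methylhept-4-en-2-yl]-3-methyl-8-methylidene-4-[(triisopropylsilyl)oxy]-1,3a,4,5,6,7,8,8a-octahydroazulen-7-yl acetate | C=C1[C@H]2CC=C(C)[C@@H]2[C@@H](O[Si](C(C)C)(C(C)C)C(C)C)[C@@H]([C@@H](C)C/C=C/C(C)(C)O)C[C@H]1OC(C)=O | intermediate
24 | (3aR,4S,5R,7R,8aS)-4-hydroxy-5-[(2S,4E)-6-hydroxy-6-methylhept-4-en-2-yl]-3-methyl-8-methylidene-1,3a,4,5,6,7,8,8a-octahydroazulen-7-yl acetate | C=C1[C@H]2CC=C(C)[C@@H]2[C@@H](O)[C@@H]([C@@H](C)C/C=C/C(C)(C)O)C[C@H]1OC(C)=O | target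

**Step count and risks**

Total steps: 17. Longest linear sequence: 16 (steps 1–9 and 11–17); step 10 makes the annulation partner.

Steps most likely to fail:

1. Step 11. The butynyl unit may be transferred with loss of silicon (allene formation) instead of annulating, or the hindered γ-silyloxy enone may react sluggishly. The fallback sets out from 13 and comes back at 18. Conjugate addition of the isopropenyl cuprate (isopropenylmagnesium bromide, CuBr·SMe2, TMSCl, THF, −78 °C) anti to the C7 silyl ether should give the trimethylsilyl enol ether F1. Regeneration of the lithium enolate (MeLi, THF, 0 °C) and alkylation with allyl iodide (HMPA, −78 °C) trans to the isopropenyl group should give the 2-allyl-3-isopropenyl ketone F2. Ring-closing metathesis (Grubbs II, CH2Cl2, 40 °C) then closes the cyclopentene and gives 18 directly, with the trans ring fusion set kinetically and no silyl group to remove.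

2. Step 3. Poor facial selectivity in the vinyl addition to the α-branched aldehyde would give a mixture of C7 epimers. The fallback sets out from 4 and comes back at 7, which is silylated to 8 as in step 4. The lactone is opened with Me(MeO)NH·HCl/AlMe3 to the hydroxy Weinreb amide F3, which is silylated (TESCl, imidazole) to the triethylsilyl ether F4. Lithium (trimethylsilyl)acetylide then gives the ynone F5. Transfer hydrogenation with RuCl(p-cymene)[(S,S)-TsDPEN] in i-PrOH sets C7 under catalyst control and gives the propargylic alcohol F6. K2CO3/MeOH removes the alkynyl silyl group to give the terminal alkyne F7, and Lindlar semi-hydrogenation gives 7.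

3. Step 13. Attack of the electrophile on both faces of the enolate, or epimerisation and elimination of the bromo ketone during step 14, would erode the C10 configuration. The fallback sets out from 18 and comes back at 21. Hydroxylation of the kinetic enolate (LiHMDS, then Davis oxaziridine, −78 °C) gives the α-hydroxy ketone F8, either C10 epimer being usable. Methylenation with excess Ph3P=CH2 gives the allylic alcohol F9, and Dess–Martin oxidation gives the cross-conjugated enone F10. Luche reduction (NaBH4, CeCl3·7H2O, MeOH, −78 °C), with axial hydride delivery from the α-face, should give the equatorial 10β-alcohol F11, and acetylation (Ac2O, DMAP, pyridine) gives 21.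

**Further compounds**

F1 | step 11 | trimethylsilyl enol ether of the 3-isopropenyl ketone (isopropenyl on C6 anti to OTIPS) | C[Si](C)(C)OC1=C[C@H](C(C)=C)[C@@H](O[Si](C(C)C)(C(C)C)C(C)C)[C@@H]([C@@H](C)CC=C)CC1
F2 | step 11 | trans-2-allyl-3-isopropenyl cycloheptanone (allyl on C2, isopropenyl on C6) | O=C1[C@@H](CC=C)[C@H](C(C)=C)[C@@H](O[Si](C(C)C)(C(C)C)C(C)C)[C@@H]([C@@H](C)CC=C)CC1
F3 | step 3 | hydroxy Weinreb amide from lactone 4 | CON(C)C(=O)[C@@H]([C@@H](C)CCO)CCC(OC)OC
F4 | step 3 | triethylsilyl ether of F3 | CON(C)C(=O)[C@@H]([C@@H](C)CCO[Si](CC)(CC)CC)CCC(OC)OC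
F5 | step 3 | trimethylsilyl ynone | C[Si](C)(C)C#CC(=O)[C@@H]([C@@H](C)CCO[Si](CC)(CC)CC)CCC(OC)OC
F6 | step 3 | (S)-propargylic alcohol (C7 set) | C[Si](C)(C)C#C[C@@H](O)[C@@H]([C@@H](C)CCO[Si](CC)(CC)CC)CCC(OC)OC
F7 | step 3 | terminal alkyne | C#C[C@@H](O)[C@@H]([C@@H](C)CCO[Si](CC)(CC)CC)CCC(OC)OC
F8 | step 13 | 10-hydroxy ketone (C10 epimers) | O=C1[C@H]2CC=C(C)[C@@H]2[C@@H](O[Si](C(C)C)(C(C)C)C(C)C)[C@@H]([C@@H](C)CC=C)CC1O
F9 | step 13 | 1-methylidene-10-ol (C10 epimers) | C=C1[C@H]2CC=C(C)[C@@H]2[C@@H](O[Si](C(C)C)(C(C)C)C(C)C)[C@@H]([C@@H](C)CC=C)CC1O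
F10 | step 13 | 1-methylidene-10-one (cross-conjugated enone) | C=C1[C@H]2CC=C(C)[C@@H]2[C@@H](O[Si](C(C)C)(C(C)C)C(C)C)[C@@H]([C@@H](C)CC=C)CC1=O
F11 | step 13 | 10β-allylic alcohol | C=C1[C@H]2CC=C(C)[C@@H]2[C@@H](O[Si](C(C)C)(C(C)C)C(C)C)[C@@H]([C@@H](C)CC=C)C[C@H]1O
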